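The 2-hydroxypropan-2-yl group on C2 of the dihydrofuran ring is read as a hydrated isopropenyl group, which makes C2 an allylic carbon. The O1–C2 bond is therefore cut back to a phenol and a π-allylpalladium unit running over C2, the later carbinol carbon and one of its methyl carbons. One asymmetric intramolecular Tsuji–Trost etherification closes the five-membered ring, sets the only stereocentre (2R) and leaves the alkene for Markovnikov hydration. Its precursor is an acetophenone whose chelated phenol stands ortho to an (E)-4-aryl-2-methylbut-2-enyl methyl carbonate, the second flanking oxygen being blocked as a MOM ether. The chalcone arm is added last by Claisen–Schmidt condensation.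

Key step: step 6

Assumption: the (R,R) enantiomer of the ligand is taken to give the 2R product, by analogy with the closure of simpler 4-(2-hydroxyaryl)-2-methylbut-2-enyl carbonates; the sense of induction is to be checked on the cyclised product, and the equally available (S,S) enantiomer is used should it prove opposite.

Step 1
Reactants: 1 acetophenone 1-(2,4-dihydroxy-6-methoxyphenyl)ethanone
Product: 2 mono-MOM ether 1-[2-hydroxy-6-methoxy-4-(methoxymethoxy)phenyl]ethanone
Conditions: MOMCl (1.1 equiv), K2CO3 (1.5 equiv), acetone, 0 °C to rt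
Reagents that add atoms: chloromethyl methyl ether (MOMCl), COCCl
Why: Williamson-type MOM ether formation takes place at the 4-hydroxyl only, because the 2-hydroxyl is tied up in a hydrogen bond to the acetyl carbonyl and is therefore less acidic and less nucleophilic.

Step 2
Reactants: 2 mono-MOM ether 1-[2-hydroxy-6-methoxy-4-(methoxymethoxy)phenyl]ethanone
Product: 3 aryl iodide 1-[2-hydroxy-3-iodo-6-methoxy-4-(methoxymethoxy)phenyl]ethanone
Conditions: NIS (1.05 equiv), DMF, 0 °C to rt, dark
Reagents that add atoms: N-iodosuccinimide (NIS), O=C1CCC(=O)N1I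
Why: Electrophilic aromatic iodination of 2-hydroxy-4,6-dialkoxyacetophenones is known to go to C3, the free position ortho to the chelated hydroxyl, and neutral NIS spares the MOM acetal and the methyl ketone; the site can be verified through the NOE contacts expected between the remaining ring hydrogen and both the OMe and OCH2O groups.

Step 3
Reactants: 3 aryl iodide 1-[2-hydroxy-3-iodo-6-methoxy-4-(methoxymethoxy)phenyl]ethanone; 4 tributyl(3-methylbut-2-enyl)stannane
Product: 5 prenyl arene 1-[2-hydroxy-6-methoxy-4-(methoxymethoxy)-3-(3-methylbut-2-enyl)phenyl]ethanone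
Conditions: Pd(PPh3)4 (5 mol %), DMF, 90 °C
Reagents that add atoms: none
Why: Stille coupling puts the prenyl group exactly on the carbon that carried iodine, which avoids the C3/C5 and O/C mixtures of direct phenoxide prenylation, and reductive elimination from the aryl(prenyl)palladium intermediate normally takes place at the unsubstituted allyl terminus to give the linear prenyl arene.

Step 4
Reactants: 5 prenyl arene 1-[2-hydroxy-6-methoxy-4-(methoxymethoxy)-3-(3-methylbut-2-enyl)phenyl]ethanone
Product: 6 allylic alcohol 1-[2-hydroxy-3-[(E)-4-hydroxy-3-methylbut-2-enyl]-6-methoxy-4-(methoxymethoxy)phenyl]ethanone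
Conditions: SeO2 (0.3 equiv), t-BuOOH (2 equiv, in decane), CH2Cl2, 0 °C to rt
Reagents that add atoms: tert-butyl hydroperoxide (oxygen atom relayed through SeO2), CC(C)(C)OO
Why: Catalytic SeO2 allylic oxidation (ene reaction followed by [2,3]-sigmatropic shift) hydroxylates the methyl group trans to the benzylic chain and thus gives the E allylic alcohol, while the Riley oxidation of an aryl methyl ketone needs hot stoichiometric SeO2 and should not compete at or below room temperature.

Step 5
Reactants: 6 allylic alcohol 1-[2-hydroxy-3-[(E)-4-hydroxy-3-methylbut-2-enyl]-6-methoxy-4-(methoxymethoxy)phenyl]ethanone; 7 methyl chloroformate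
Product: 8 allylic carbonate methyl (E)-4-[3-acetyl-2-hydroxy-4-methoxy-6-(methoxymethoxy)phenyl]-2-methylbut-2-enyl carbonate
Conditions: pyridine (2 equiv), CH2Cl2, 0 °C
Reagents that add atoms: none
Why: O-Acylation with a chloroformate is much faster at the unhindered primary allylic alcohol than at the phenol, which is hydrogen-bonded to the acetyl group and flanked by two ortho substituents, so one equivalent of 7 at 0 °C should give the mono-carbonate.

Step 6
Reactants: 8 allylic carbonate methyl (E)-4-[3-acetyl-2-hydroxy-4-methoxy-6-(methoxymethoxy)phenyl]-2-methylbut-2-enyl carbonate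
Product: 9 isopropenyl dihydrobenzofuran 1-[(2R)-6-methoxy-4-(methoxymethoxy)-2-(prop-1-en-2-yl)-2,3-dihydro-1-benzofuran-7-yl]ethanone
Conditions: Pd2(dba)3·CHCl3 (2.5 mol %), (1R,2R)-N,N'-bis(2-diphenylphosphinobenzoyl)cyclohexane-1,2-diamine (7.5 mol %), AcOH (1 equiv), degassed CH2Cl2, rt
Reagents that add atoms: none
Why: Zerovalent palladium ionises the allylic carbonate with loss of CO2 and methoxide to a 2-methyl-π-allyl complex in which the E alkene geometry places the benzylic chain syn, and the phenol oxygen next to the acetyl group then attacks the CH terminus on the face away from palladium to form O1–C2. The closest known reaction type is the asymmetric intramolecular Tsuji–Trost O-allylation of phenols, which is established for 2-vinyl and 2-isopropenyl dihydrobenzofurans and for chromans. The dihydrofuran ring closes in the 5-exo mode; attack at the CH2 terminus would be a 7-endo closure that has to accommodate the syn allyl geometry in a seven-membered ring and should not compete. C2, the only new stereocentre, is controlled by the twofold-symmetric ligand under Curtin–Hammett conditions: the two diastereomeric complexes exchange the palladium face through the σ-allyl form bound at the unsubstituted CH2 terminus, and AcOH keeps most of the phenol protonated so that this exchange stays faster than ring closure. The step needs site selectivity between the two oxygen atoms that flank the side chain, and the MOM ether on the oxygen para to the acetyl group secures it by leaving a single free phenol. O- over C-attack is secured by the acidity gap between the chelated phenol and the methyl ketone.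

Step 7
Reactants: 9 isopropenyl dihydrobenzofuran 1-[(2R)-6-methoxy-4-(methoxymethoxy)-2-(prop-1-en-2-yl)-2,3-dihydro-1-benzofuran-7-yl]ethanone
Product: 10 tertiary alcohol 1-[(2R)-2-(2-hydroxypropan-2-yl)-6-methoxy-4-(methoxymethoxy)-2,3-dihydro-1-benzofuran-7-yl]ethanone
Conditions: Co(acac)2 (20 mol %), PhSiH3 (2 equiv), O2 (1 atm), THF, rt
Reagents that add atoms: dioxygen, O=O
Why: Mukaiyama hydration (hydrogen-atom transfer to the CH2 terminus from the hydride generated from Co(acac)2 and PhSiH3, trapping of the tertiary radical by O2 and reduction of the peroxide) gives the Markovnikov tertiary alcohol without touching C2, the aryl ketone or the MOM ether, and it is run before the enone is built because the enone would be reduced under these conditions.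

Step 8
Reactants: 11 aldehyde 4-hydroxybenzaldehyde
Product: 12 aldehyde 4-(methoxymethoxy)benzaldehyde
Conditions: MOMCl (1.2 equiv), K2CO3 (2 equiv), acetone, rt
Reagents that add atoms: chloromethyl methyl ether (MOMCl), COCCl
Why: Williamson-type MOM ether formation masks the phenol, whose anion would otherwise deactivate the aldehyde toward enolate addition in step 9.

Step 9
Reactants: 10 tertiary alcohol 1-[(2R)-2-(2-hydroxypropan-2-yl)-6-methoxy-4-(methoxymethoxy)-2,3-dihydro-1-benzofuran-7-yl]ethanone; 12 aldehyde 4-(methoxymethoxy)benzaldehyde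
Product: 13 protected chalcone (E)-1-[(2R)-2-(2-hydroxypropan-2-yl)-6-methoxy-4-(methoxymethoxy)-2,3-dihydro-1-benzofuran-7-yl]-3-[4-(methoxymethoxy)phenyl]prop-2-en-1-one
Conditions: KOH (aq), MeOH, rt to 50 °C
Reagents that add atoms: none
Why: Claisen–Schmidt condensation (aldol addition of the methyl ketone enolate to the non-enolisable aldehyde, then E1cB dehydration) gives the thermodynamically preferred E enone as it does routinely with 2,4,6-trialkoxyacetophenones, and hydroxide affects neither the MOM ethers, the tertiary alcohol nor the non-acidic C2–H.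

Step 10
Reactants: 13 protected chalcone (E)-1-[(2R)-2-(2-hydroxypropan-2-yl)-6-methoxy-4-(methoxymethoxy)-2,3-dihydro-1-benzofuran-7-yl]-3-[4-(methoxymethoxy)phenyl]prop-2-en-1-one
Product: 14 target chalcone (E)-1-[(2R)-4-hydroxy-2-(2-hydroxypropan-2-yl)-6-methoxy-2,3-dihydro-1-benzofuran-7-yl]-3-(4-hydroxyphenyl)prop-2-en-1-one
Conditions: HCl (aq, 3 M), MeOH, rt to 40 °C
Reagents that add atoms: none
Why: Acid-catalysed acetal exchange with methanol removes both phenolic MOM groups under conditions too mild to ionise the tertiary alcohol, which is deactivated by the neighbouring ring oxygen, and flavanone formation is impossible because both positions ortho to the carbonyl carry ether oxygens.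

Compound list
1 | acetophenone 1-(2,4-dihydroxy-6-methoxyphenyl)ethanone | CC(=O)c1c(O)cc(O)cc1OC | starting material
2 | mono-MOM ether 1-[2-hydroxy-6-methoxy-4-(methoxymethoxy)phenyl]ethanone | CC(=O)c1c(O)cc(OCOC)cc1OC | intermediate
3 | aryl iodide 1-[2-hydroxy-3-iodo-6-methoxy-4-(methoxymethoxy)phenyl]ethanone | CC(=O)c1c(O)c(I)c(OCOC)cc1OC | intermediate
4 | tributyl(3-methylbut-2-enyl)stannane | CCCC[Sn](CCCC)(CCCC)CC=C(C)C | starting material
5 | prenyl arene 1-[2-hydroxy-6-methoxy-4-(methoxymethoxy)-3-(3-methylbut-2-enyl)phenyl]ethanone | CC(=O)c1c(O)c(CC=C(C)C)c(OCOC)cc1OC | intermediate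
6 | allylic alcohol 1-[2-hydroxy-3-[(E)-4-hydroxy-3-methylbut-2-enyl]-6-methoxy-4-(methoxymethoxy)phenyl]ethanone | CC(=O)c1c(O)c(C/C=C(\C)CO)c(OCOC)cc1OC | intermediate
7 | methyl chloroformate | COC(=O)Cl | starting material
8 | allylic carbonate methyl (E)-4-[3-acetyl-2-hydroxy-4-methoxy-6-(methoxymethoxy)phenyl]-2-methylbut-2-enyl carbonate | CC(=O)c1c(OC)cc(OCOC)c(C/C=C(\C)COC(=O)OC)c1O | intermediate
9 | isopropenyl dihydrobenzofuran 1-[(2R)-6-methoxy-4-(methoxymethoxy)-2-(prop-1-en-2-yl)-2,3-dihydro-1-benzofuran-7-yl]ethanone | CC(=O)c1c(OC)cc(OCOC)c2c1O[C@@H](C(C)=C)C2 | intermediate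
10 | tertiary alcohol 1-[(2R)-2-(2-hydroxypropan-2-yl)-6-methoxy-4-(methoxymethoxy)-2,3-dihydro-1-benzofuran-7-yl]ethanone | CC(=O)c1c(OC)cc(OCOC)c2c1O[C@@H](C(C)(C)O)C2 | intermediate
11 | aldehyde 4-hydroxybenzaldehyde | O=Cc1ccc(O)cc1 | starting material
12 | aldehyde 4-(methoxymethoxy)benzaldehyde | COCOc1ccc(C=O)cc1 | intermediate
13 | protected chalcone (E)-1-[(2R)-2-(2-hydroxypropan-2-yl)-6-methoxy-4-(methoxymethoxy)-2,3-dihydro-1-benzofuran-7-yl]-3-[4-(methoxymethoxy)phenyl]prop-2-en-1-one | COCOc1ccc(/C=C/C(=O)c2c(OC)cc(OCOC)c3c2O[C@@H](C(C)(C)O)C3)cc1 | intermediate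
14 | target chalcone (E)-1-[(2R)-4-hydroxy-2-(2-hydroxypropan-2-yl)-6-methoxy-2,3-dihydro-1-benzofuran-7-yl]-3-(4-hydroxyphenyl)prop-2-en-1-one | COc1cc(O)c2c(c1C(=O)/C=C/c1ccc(O)cc1)O[C@@H](C(C)(C)O)C2 | target

Total step count: 10
Longest linear sequence: 9 steps (steps 1 to 7, 9 and 10; step 8 is a one-step side branch)

Steps most likely to fail

Step 6. Ring closure by the acidic, acetyl-chelated phenoxide may outrun the face exchange of the π-allyl complex, so that enantioselection erodes. Ionisation may also be followed by β-hydride loss instead of C–O bond formation. The fallback sets out from 6 and comes back at 10, bypassing steps 5 to 7, and sets the stereocentre by reagent-controlled epoxidation instead of π-allyl chemistry.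
- Sharpless asymmetric epoxidation of 6 uses t-BuOOH, 4 Å sieves, CH2Cl2 and −20 °C, with Ti(OiPr)4 and L-(+)-diethyl tartrate in stoichiometric amount because the phenol also binds titanium. It should give 1-[2-hydroxy-3-{[(2S,3S)-3-(hydroxymethyl)-3-methyloxiran-2-yl]methyl}-6-methoxy-4-(methoxymethoxy)phenyl]ethanone F1, the sense following that of simple (E)-alk-2-en-1-ols.
- K2CO3 in DMF at rt then lets the phenoxide open the oxirane at its CH carbon (5-exo-tet, inversion). This gives 1-[(2R)-2-[(2S)-1,2-dihydroxypropan-2-yl]-6-methoxy-4-(methoxymethoxy)-2,3-dihydro-1-benzofuran-7-yl]ethanone F2.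
- I2, PPh3 and imidazole convert the primary hydroxyl selectively into 1-[(2R)-2-[(2R)-2-hydroxy-1-iodopropan-2-yl]-6-methoxy-4-(methoxymethoxy)-2,3-dihydro-1-benzofuran-7-yl]ethanone F3.
- Bu3SnH with AIBN in toluene at 80 °C replaces iodine by hydrogen to deliver 10.

Step 4. The allylic alcohol may be over-oxidised to the aldehyde stage, the electron-rich phenol ring may suffer oxidative damage, or conversion may stall. The fallback sets out from 5 and comes back at 6, and exchanges the alkene terminus instead of oxidising a C–H bond.
- Cross-metathesis of the prenyl alkene of 5 with methacrolein (second-generation Hoveyda–Grubbs catalyst, CH2Cl2, 40 °C) should give (E)-4-[3-acetyl-2-hydroxy-4-methoxy-6-(methoxymethoxy)phenyl]-2-methylbut-2-enal F4.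
- Luche reduction (NaBH4, CeCl3·7H2O, MeOH, −20 °C) reduces the aldehyde but not the deactivated, chelated aryl ketone, giving 6.

Step 3. Oxidative addition and transmetalation at the doubly ortho-substituted, electron-rich iodide may be slow enough for protodeiodination to intervene. The prenyl group may also be transferred with allylic transposition. The fallback sets out from 1 and comes back at 5, bypassing steps 1 to 3, and uses anionic C-alkylation instead of cross-coupling.
- The phenoxide of 1 is alkylated with prenyl bromide (KOH, MeOH, 0 °C to rt) at the carbon between the two hydroxyl groups. This gives 1-[2,4-dihydroxy-6-methoxy-3-(3-methylbut-2-enyl)phenyl]ethanone F5, which has to be separated chromatographically from the O-alkylation and C5-alkylation products.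
- Selective MOM protection of the non-chelated hydroxyl (MOMCl, K2CO3, acetone) then gives 5.

Further compounds
F1 | step 6 | 1-[2-hydroxy-3-{[(2S,3S)-3-(hydroxymethyl)-3-methyloxiran-2-yl]methyl}-6-methoxy-4-(methoxymethoxy)phenyl]ethanone | CC(=O)c1c(O)c(C[C@@H]2O[C@@]2(C)CO)c(OCOC)cc1OC
F2 | step 6 | 1-[(2R)-2-[(2S)-1,2-dihydroxypropan-2-yl]-6-methoxy-4-(methoxymethoxy)-2,3-dihydro-1-benzofuran-7-yl]ethanone | CC(=O)c1c(OC)cc(OCOC)c2c1O[C@@H]([C@@](C)(O)CO)C2
F3 | step 6 | 1-[(2R)-2-[(2R)-2-hydroxy-1-iodopropan-2-yl]-6-methoxy-4-(methoxymethoxy)-2,3-dihydro-1-benzofuran-7-yl]ethanone | CC(=O)c1c(OC)cc(OCOC)c2c1O[C@@H]([C@@](C)(O)CI)C2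
F4 | step 4 | (E)-4-[3-acetyl-2-hydroxy-4-methoxy-6-(methoxymethoxy)phenyl]-2-methylbut-2-enal | CC(=O)c1c(O)c(C/C=C(\C)C=O)c(OCOC)cc1OC
F5 | step 3 | 1-[2,4-dihydroxy-6-methoxy-3-(3-methylbut-2-enyl)phenyl]ethanone | CC(=O)c1c(O)c(CC=C(C)C)c(O)cc1OC
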